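**Retrosynthetic overview**
- The target is opened at the ester (Yamaguchi) into a bicyclic dienone alcohol and (2E,4E,6R)-6-hydroxy-6-methylocta-2,4-dienoic acid; the hydroxyl next to the ring ketone is put in last by enolate oxidation.
- The dienone alcohol comes from a bicyclic ene-dione (ketone reduction, then γ,δ-dehydrogenation); ring B is closed by aldol condensation of a triketone made by Michael addition of 2,3-dimethylcyclohexane-1,4-dione to methyl vinyl ketone.
- Key step: that six-membered ring A dione is made from 2-methylcyclopentane-1,3-dione by a one-carbon ring expansion (zinc ethylidene carbenoid, cyclopropanolate fragmentation), which puts the two methyl-bearing carbons side by side.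
- The acid comes from methyl (2E,4E)-6-oxohepta-2,4-dienoate (asymmetric ethyl addition), itself a Heck product of methyl (E)-3-iodoprop-2-enoate and methyl vinyl ketone.
- Ring order: ring A (ring expansion) first, then ring B (annulation).

Assumption: methyl (E)-3-iodoprop-2-enoate is taken as a catalogue compound.

**Route**

Step 1
Reactants: 1 2-methylcyclopentane-1,3-dione
Product: 2 2,3-dimethylcyclohexane-1,4-dione (cis/trans mixture, stereocentres labile)
Conditions: Et2Zn (3 equiv), CH3CHI2 (3 equiv), CH2Cl2, 0 °C to rt; aq NH4Cl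
Reagents that add atoms: 1,1-diiodoethane CC(I)I
Why: Zinc-carbenoid homologation of a β-dicarbonyl (Zercher-type chain extension): the zinc enolate of 1 is cyclopropanated by EtZnCH(I)CH3 and the donor–acceptor cyclopropanolate fragments at the former C1–C2 bond, a non-pericyclic one-carbon ring expansion to the 1,4-dione whose two enolisable stereocentres are deliberately left unset.

Step 2
Reactants: 2 2,3-dimethylcyclohexane-1,4-dione; 3 but-3-en-2-one
Product: 4 (2R,3R)-2,3-dimethyl-2-(3-oxobutyl)cyclohexane-1,4-dione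
Conditions: 9-amino-9-deoxy-epi-quinine (20 mol %), CF3CO2H (40 mol %), toluene, 30 °C, 3 added over 12 h
Reagents that add atoms: none
Why: Proposed new method: the primary amine forms the more substituted enamine at either carbonyl of 2 (the cis, trans and enantiomeric forms of 2 interconvert through these enamines and iminium ions, so all material funnels through one pathway), the protonated quinuclidine holds and activates 3 on one enamine face, and C–C bond formation anti to the neighbouring pseudoaxial methyl gives the quaternary centre (2R) with the methyls cis (3R) in an enantioconvergent Michael addition, the pseudo-enantiomeric epi-quinidine amine being used instead if the facial sense proves opposite; the closest known reactions are the stoichiometric 1-phenylethylamine-imine Michael addition of 2-methylcyclohexanone to vinyl ketones and primary-amine-catalysed Michael additions of α-branched cyclic ketones to acrylates.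

Step 3
Reactants: 4 (2R,3R)-2,3-dimethyl-2-(3-oxobutyl)cyclohexane-1,4-dione
Product: 5 (4aR,5R)-4a,5-dimethyl-4,4a,7,8-tetrahydronaphthalene-2,6(3H,5H)-dione
Conditions: pyrrolidine (0.3 equiv), AcOH (0.3 equiv), t-BuOMe, 40 °C
Reagents that add atoms: none
Why: Intramolecular aldol condensation (second stage of a Robinson annulation) through the pyrrolidine enamine of the methyl ketone closes ring B onto the ring carbonyl next to the quaternary carbon and dehydrates to the enone, while the secondary amine forms only the less substituted enamine of the other ring ketone, so the methine set in step 2 is not epimerised.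

Step 4
Reactants: 5 (4aR,5R)-4a,5-dimethyl-4,4a,7,8-tetrahydronaphthalene-2,6(3H,5H)-dione
Product: 6 (4aR,5R,6S)-6-hydroxy-4a,5-dimethyl-4,4a,5,6,7,8-hexahydronaphthalen-2(3H)-one
Conditions: LiBH(s-Bu)3 (1.05 equiv), THF, −78 °C; H2O
Reagents that add atoms: none
Why: Chemo- and diastereoselective hydride reduction: the bulky borohydride takes the saturated ketone in preference to the β,β-disubstituted enone and attacks it from the face opposite the axial angular methyl (equatorial attack), giving the axial 6S alcohol cis to both methyl groups.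

Step 5
Reactants: 6 (4aR,5R,6S)-6-hydroxy-4a,5-dimethyl-4,4a,5,6,7,8-hexahydronaphthalen-2(3H)-one
Product: 7 (4aR,5R,6S)-6-hydroxy-4a,5-dimethyl-4,4a,5,6-tetrahydronaphthalen-2(3H)-one
Conditions: chloranil (1.3 equiv), t-BuOH, reflux
Reagents that add atoms: none
Why: Quinone γ,δ-dehydrogenation: chloranil abstracts hydride from C7 of the extended dienol of the enone (the classical conversion of a 4-en-3-one into a 4,6-dien-3-one), placing the C7=C8 double bond in conjugation without touching a stereocentre.

Step 6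
Reactants: 8 methyl (E)-3-iodoprop-2-enoate; 3 but-3-en-2-one
Product: 9 methyl (2E,4E)-6-oxohepta-2,4-dienoate
Conditions: Pd(OAc)2 (5 mol %), NaHCO3, n-Bu4NCl, DMF, rt
Reagents that add atoms: none
Why: Mizoroki–Heck coupling under ligand-free phase-transfer (Jeffery) conditions: oxidative addition of the vinyl iodide to zerovalent palladium with retention, insertion at the terminal carbon of 3 and syn β-hydride elimination give the (2E,4E)-dienone ester.

Step 7
Reactants: 9 methyl (2E,4E)-6-oxohepta-2,4-dienoate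
Product: 10 methyl (2E,4E,6R)-6-hydroxy-6-methylocta-2,4-dienoate
Conditions: Et2Zn (2 equiv), Ti(OiPr)4 (1.2 equiv), trans-1,2-bis(hydroxycamphorsulfonamido)cyclohexane ligand (10 mol %, antipode giving 6R), toluene, rt; H2O
Reagents that add atoms: diethylzinc CC[Zn]CC
Why: Catalytic asymmetric 1,2-addition of diethylzinc to a methyl ketone (titanium bis(sulfonamide)-diol catalysis): the catalyst tells the methyl group from the large dienyl group and delivers ethyl to one carbonyl face, setting the 6R tertiary carbinol, while the ester is inert to the organozinc.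

Step 8
Reactants: 10 methyl (2E,4E,6R)-6-hydroxy-6-methylocta-2,4-dienoate
Product: 11 (2E,4E,6R)-6-hydroxy-6-methylocta-2,4-dienoic acid
Conditions: LiOH·H2O (3 equiv), THF/H2O, 0 °C to rt; 1 M HCl to pH 4 at 0 °C
Reagents that add atoms: lithium hydroxide [Li+].[OH-]
Why: Saponification of the methyl ester, which leaves the base-stable tertiary allylic alcohol and the E,E-diene untouched, with cold, mild acidification to avoid ionising the carbinol.

Step 9
Reactants: 11 (2E,4E,6R)-6-hydroxy-6-methylocta-2,4-dienoic acid; 7 (4aR,5R,6S)-6-hydroxy-4a,5-dimethyl-4,4a,5,6-tetrahydronaphthalen-2(3H)-one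
Product: 13 (1R,2S,8aR)-1,8a-dimethyl-6-oxo-1,2,6,7,8,8a-hexahydronaphthalen-2-yl (2E,4E,6R)-6-hydroxy-6-methylocta-2,4-dienoate, via mixed trichlorobenzoic anhydride 12 (not isolated)
Conditions: 11, 2,4,6-Cl3C6H2COCl, Et3N, THF, rt; then 7, DMAP (0.2 equiv), toluene, 40 °C
Reagents that add atoms: none
Why: Yamaguchi esterification: DMAP attacks the mixed anhydride at the less hindered dienoyl carbonyl and the acylpyridinium acylates the hindered secondary allylic alcohol with retention at the carbinol carbon, while the tertiary alcohol of the acid does not compete.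

Step 10
Reactants: 13 (1R,2S,8aR)-1,8a-dimethyl-6-oxo-1,2,6,7,8,8a-hexahydronaphthalen-2-yl (2E,4E,6R)-6-hydroxy-6-methylocta-2,4-dienoate
Product: 15 (1R,2S,7R,8aR)-7-hydroxy-1,8a-dimethyl-6-oxo-1,2,6,7,8,8a-hexahydronaphthalen-2-yl (2E,4E,6R)-6-hydroxy-6-methylocta-2,4-dienoate, via disodium dienolate 14 (not isolated)
Conditions: NaN(SiMe3)2 (2.2 equiv), THF, −78 °C; trans-2-(phenylsulfonyl)-3-phenyloxaziridine (1.3 equiv), −78 °C; AcOH
Reagents that add atoms: trans-2-(phenylsulfonyl)-3-phenyloxaziridine O=S(=O)(N1OC1c1ccccc1)c1ccccc1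
Why: Davis hydroxylation of a kinetic enolate: the amide base removes the tertiary OH proton and the α′ proton of the dienone, and the oxaziridine transfers oxygen to C7 from the face opposite the pseudoaxial angular methyl, giving the equatorial 7R alcohol, which is also the thermodynamically preferred epimer.

**Compound list**
1 | 2-methylcyclopentane-1,3-dione | CC1C(=O)CCC1=O | starting material
2 | 2,3-dimethylcyclohexane-1,4-dione (cis/trans mixture, stereocentres labile) | CC1C(C)C(=O)CCC1=O | intermediate
3 | but-3-en-2-one | CC(=O)C=C | starting material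
4 | (2R,3R)-2,3-dimethyl-2-(3-oxobutyl)cyclohexane-1,4-dione | O=C1CCC(=O)[C@](C)(CCC(C)=O)[C@H]1C | intermediate
5 | (4aR,5R)-4a,5-dimethyl-4,4a,7,8-tetrahydronaphthalene-2,6(3H,5H)-dione | O=C1CCC2=CC(=O)CC[C@]2(C)[C@H]1C | intermediate
6 | (4aR,5R,6S)-6-hydroxy-4a,5-dimethyl-4,4a,5,6,7,8-hexahydronaphthalen-2(3H)-one | O[C@H]1CCC2=CC(=O)CC[C@]2(C)[C@H]1C | intermediate
7 | (4aR,5R,6S)-6-hydroxy-4a,5-dimethyl-4,4a,5,6-tetrahydronaphthalen-2(3H)-one | O[C@H]1C=CC2=CC(=O)CC[C@]2(C)[C@H]1C | intermediate
8 | methyl (E)-3-iodoprop-2-enoate | COC(=O)/C=C/I | starting material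
9 | methyl (2E,4E)-6-oxohepta-2,4-dienoate | COC(=O)/C=C/C=C/C(C)=O | intermediate
10 | methyl (2E,4E,6R)-6-hydroxy-6-methylocta-2,4-dienoate | CC[C@@](C)(O)/C=C/C=C/C(=O)OC | intermediate
11 | (2E,4E,6R)-6-hydroxy-6-methylocta-2,4-dienoic acid | CC[C@@](C)(O)/C=C/C=C/C(=O)O | intermediate
12 | (2E,4E,6R)-6-hydroxy-6-methylocta-2,4-dienoic 2,4,6-trichlorobenzoic anhydride (not isolated) | CC[C@@](C)(O)/C=C/C=C/C(=O)OC(=O)c1c(Cl)cc(Cl)cc1Cl | intermediate
13 | (1R,2S,8aR)-1,8a-dimethyl-6-oxo-1,2,6,7,8,8a-hexahydronaphthalen-2-yl (2E,4E,6R)-6-hydroxy-6-methylocta-2,4-dienoate | CC[C@@](C)(O)/C=C/C=C/C(=O)O[C@H]1C=CC2=CC(=O)CC[C@]2(C)[C@H]1C | intermediate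
14 | disodium alkoxide/cross-conjugated dienolate of 13 (not isolated) | [Na+].[Na+].CC[C@@](C)([O-])/C=C/C=C/C(=O)O[C@H]1C=CC2=CC([O-])=CC[C@]2(C)[C@H]1C | intermediate
15 | (1R,2S,7R,8aR)-7-hydroxy-1,8a-dimethyl-6-oxo-1,2,6,7,8,8a-hexahydronaphthalen-2-yl (2E,4E,6R)-6-hydroxy-6-methylocta-2,4-dienoate | CC[C@@](C)(O)/C=C/C=C/C(=O)O[C@H]1C=CC2=CC(=O)[C@H](O)C[C@]2(C)[C@H]1C | target

**Totals**
Total steps: 10. Longest linear sequence: 7 (steps 1, 2, 3, 4, 5, 9, 10).

**Steps most likely to fail**

Step 2 (the proposed new reaction). The catalyst may be alkylated by 3, the hindered enamine may turn over slowly, and the methine next to the new quaternary carbon may erode if the product ketone also forms an enamine. The fallback is known auxiliary chemistry and sets out from 2. Condensation with (R)-1-phenylethylamine (toluene, cat. TsOH, Dean–Stark) gives the imine 2,3-dimethyl-4-{[(1R)-1-phenylethyl]imino}cyclohexan-1-one F1. Its secondary enamine tautomer adds to 3 (THF, rt, aza-ene-type Michael addition) to give (2R,3R)-2,3-dimethyl-3-(3-oxobutyl)-4-{[(1R)-1-phenylethyl]imino}cyclohexan-1-one F2. Hydrolysis with aqueous AcOH returns to the route at 4.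

Step 5. Chloranil dehydrogenation next to a free carbinol may stall or over-oxidise. The fallback replaces hydride abstraction by halogenation and elimination and sets out from 6. TMSOTf/Et3N gives (4aR,5R,6S)-4a,5-dimethyl-2,6-bis[(trimethylsilyl)oxy]-3,4,4a,5,6,7-hexahydronaphthalene F3. NBS (THF, 0 °C, then dilute acid) brominates the γ-carbon to (4aR,5R,6S)-8-bromo-6-hydroxy-4a,5-dimethyl-4,4a,5,6,7,8-hexahydronaphthalen-2(3H)-one F4 (C8 epimers). Li2CO3/LiBr in DMF at 100 °C eliminates HBr and rejoins the route at 7.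

Step 10. Late enolate oxidation of the full ester may suffer from deprotonation at the acyloxy-bearing carbon or attack on the dienoate. The fallback hydroxylates before esterification and sets out from 7. NaN(SiMe3)2 (2.2 equiv) and the same oxaziridine give (3R,4aR,5R,6S)-3,6-dihydroxy-4a,5-dimethyl-4,4a,5,6-tetrahydronaphthalen-2(3H)-one F5. TBSCl/imidazole silylates the less hindered hydroxyl next to the ketone to give (3R,4aR,5R,6S)-3-[(tert-butyldimethylsilyl)oxy]-6-hydroxy-4a,5-dimethyl-4,4a,5,6-tetrahydronaphthalen-2(3H)-one F6. Esterification with 11 under the conditions of step 9 gives (1R,2S,7R,8aR)-7-[(tert-butyldimethylsilyl)oxy]-1,8a-dimethyl-6-oxo-1,2,6,7,8,8a-hexahydronaphthalen-2-yl (2E,4E,6R)-6-hydroxy-6-methylocta-2,4-dienoate F7. HF·pyridine then removes the silyl group and arrives at 15.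

**Further compounds**
F1 | step 2 | 2,3-dimethyl-4-{[(1R)-1-phenylethyl]imino}cyclohexan-1-one | C[C@@H](N=C1CCC(=O)C(C)C1C)c1ccccc1
F2 | step 2 | (2R,3R)-2,3-dimethyl-3-(3-oxobutyl)-4-{[(1R)-1-phenylethyl]imino}cyclohexan-1-one | C[C@@H](N=C1CCC(=O)[C@H](C)[C@@]1(C)CCC(C)=O)c1ccccc1
F3 | step 5 | (4aR,5R,6S)-4a,5-dimethyl-2,6-bis[(trimethylsilyl)oxy]-3,4,4a,5,6,7-hexahydronaphthalene | C[Si](C)(C)O[C@H]1CC=C2C=C(O[Si](C)(C)C)CC[C@]2(C)[C@H]1C
F4 | step 5 | (4aR,5R,6S)-8-bromo-6-hydroxy-4a,5-dimethyl-4,4a,5,6,7,8-hexahydronaphthalen-2(3H)-one | O[C@H]1CC(Br)C2=CC(=O)CC[C@]2(C)[C@H]1C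
F5 | step 10 | (3R,4aR,5R,6S)-3,6-dihydroxy-4a,5-dimethyl-4,4a,5,6-tetrahydronaphthalen-2(3H)-one | O[C@H]1C=CC2=CC(=O)[C@H](O)C[C@]2(C)[C@H]1C
F6 | step 10 | (3R,4aR,5R,6S)-3-[(tert-butyldimethylsilyl)oxy]-6-hydroxy-4a,5-dimethyl-4,4a,5,6-tetrahydronaphthalen-2(3H)-one | O[C@H]1C=CC2=CC(=O)[C@H](O[Si](C)(C)C(C)(C)C)C[C@]2(C)[C@H]1C
F7 | step 10 | (1R,2S,7R,8aR)-7-[(tert-butyldimethylsilyl)oxy]-1,8a-dimethyl-6-oxo-1,2,6,7,8,8a-hexahydronaphthalen-2-yl (2E,4E,6R)-6-hydroxy-6-methylocta-2,4-dienoate | CC[C@@](C)(O)/C=C/C=C/C(=O)O[C@H]1C=CC2=CC(=O)[C@H](O[Si](C)(C)C(C)(C)C)C[C@]2(C)[C@H]1C
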